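The data come from a simulation on assumed constants; scatter was added.

I started from a small stock: the X that stands in the flask while X is being fed.

| setting | Tuesday's | Friday's | Wednesday's | Monday's | eta | gamma | epsilon | beta | alpha |
|---|---|---|---|---|---|---|---|---|---|
| X | 0.050 M | 0.050 M | 0.050 M | 0.025 M | 0.050 M | 0.050 M | 0.050 M (fed, over 80 min) | 0.050 M (fed, over 80 min) | 0.050 M |
| L | 1.05 equiv | 0.70 equiv | 1.6 equiv | 1.05 equiv | 1.05 equiv | 1.05 equiv (fed, over 20 min) | 1.05 equiv | 1.05 equiv | 1.05 equiv (fed, over 80 min) |
| D | 9.1 mol% | 9.1 mol% | 9.1 mol% | 9.1 mol% | 9.1 mol% | 9.1 mol% | 9.1 mol% | 9.1 mol% | 9.1 mol% |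
| temperature | 0 °C | 11 °C | 0 °C | 11 °C |  | 5 °C | 5 °C |  | 5 °C |
| remark | run made earlier | run made earlier | run made earlier | run made earlier | everything together at the start at −15 °C, warmed to 5 °C at 80 min | all else is in the flask from the start; the feed brings no volume worth counting | all else is in the flask from the start; the feed brings no volume worth counting | the addition at −15 °C, then warmed to 5 °C; the feed brings no volume worth counting | all else is in the flask from the start; the feed brings no volume worth counting |
| time |  |  |  |  | 3.0 h | 3.0 h | 3.0 h | 3.0 h | 3.0 h |

- Tuesday's (time / min: J / %, E / %): 20.0: 36, 60; 40.0: 40, 59; 60.0: 42, 60; 80.0: 41, 62; 120: 37, 60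
- Friday's (time / min: J / %, E / %): 8.00: 53, 45; 15.0: 55, 46; 30.0: 54, 48; 60.0: 52, 46; 120: 47, 49
- Wednesday's (time / min: J / %, E / %): 20.0: 26, 72; 40.0: 26, 71; 60.0: 31, 71; 80.0: 28, 70; 120: 28, 75
- Monday's (time / min: J / %, E / %): 10.0: 57, 37; 25.0: 57, 43; 50.0: 57, 42; 80.0: 55, 44; 120: 53, 43

(scatter of a reading: 2 percentage points)

- in percentages every species weighs as the X in it: one J counts as two

- the flask with the highest amount of J, in percent of the X charged ("all alike" if they lie within 1.5 percentage points) (eta / gamma / epsilon / beta / alpha / all alike)
- final J, as a percentage of the X charged, in eta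
- final J, as a percentage of the X charged, in gamma
- final J, as a percentage of the X charged, in epsilon
- final J, as a percentage of the X charged, in beta
- final J, as a percentage of the X charged, in alpha

I took J to form from two X and E from X with L and D, so the two paths share X in the ratio cX/(g·cL), where g is the selectivity factor at this loading and a charge of 0.050 M of X.

What is g? With cL held at its mean, a batch gives E the share a·ln(1 + 1/a), where a is g times mean L in equivalents. Tuesday's reading of 60% E at 60.0 min means a mean L of 0.750 and needs a = 0.619, so I read g = 0.826 at 0 °C, and I used it unchanged at 5 °C.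

How much X stands in epsilon? Monday's readings at 10.0 min leave 6.00% of X unaccounted for, a rough figure given the scatter. Taking that as the X left, its decay, times the E share of the product, gives 0.111 /min for the E path in Monday's run. Scaled to epsilon's cD and to a mean L of 0.550 equivalents, with no correction for temperature, this becomes 0.358 /min. Feed rate divided by that rate constant is 3.49% of the charge, the mean standing stock of X.

What does that stock give? It is smaller than g times mean L, 0.454, so J takes a share s/(s + g·L) = 7.13% in epsilon. Feeding L starts cL at zero and pushes the ratio the other way, so I expected alpha, with the slower feed, above gamma.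

The forecast named alpha, with 31% in eta, 58% in gamma, 36% in epsilon, 32% in beta and 70% in alpha. It held that “Feeding X leaves L/K unchanged, so selectivity stays the same”, and on epsilon my reckoning differs from it.

The flasks gave 35.4% in eta, 78.6% in gamma, 10.9% in epsilon, 16.1% in beta and 88.0% in alpha, so alpha stood highest.

    2 X → J (k = 0.110 /M/s, Ea = 44.0 kJ/mol)
    X + L + D → D + E (k = 36.0 /M²/s, Ea = 35.0 kJ/mol)
    (constants at 5 °C)

Epsilon's 10.9% lies above my 7.13% and below the forecast's 36%. In epsilon X stood at 7.24% at the end of the feed, a single moment, while my 3.49% was a mean over the feed. Both flasks have come to rest by the asked time: X is 0% in epsilon and 0% in alpha, though 15% and 89% of their L remain. Ten times the time leaves J at 10.9% in epsilon and 88.0% in alpha at 30.0 h.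

For epsilon dosed over 7.98 min, my reckoning makes the stock 35.0% and the same formula gives 43.5% J. The computed flask gives 26.9%, below that figure.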